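**Assumption:** the SMILES is read as (3S,3aS,6S,6aR), meaning all four ring hydrogens are cis and both aryl groups are endo. Compounds 1, 2, 4 and 6 are bought; 4 is recovered in step 4.

## Retrosynthetic overview

1. 15 ⇐ 14: H2 adds to the C3a=C6a butenolide from the face opposite the two cis aryl groups, which sets both bridgeheads (all-cis); the benzyl ethers fall in the same operation.
2. 14 ⇐ 11 ⇐ 10: α-selenenylation and selenoxide syn-elimination of the exo,exo lactone. Quinone methide trapping can only give exo aryl groups, so C3 and C6 are kept and the two bridgeheads are erased and re-set.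
3. 10 ⇐ 5 + 7: one-pot oxidative 8–8′ phenoxy-radical cross-coupling → bis-quinone methide → double 5-exo oxa-cyclisation. A C2-symmetric pyrrolidine amide steers the C8 face and leaves during lactonisation.
4. 5 ⇐ 1 + 2 + 4; 7 ⇐ 6.
5. Ring order: tetrahydrofuran ring first, lactone ring second, both in step 4; no ring is made or broken afterwards.

## Route

Step 1
Reactants: 1 3-(benzyloxy)-4-hydroxybenzaldehyde; 2 malonic acid
Product: 3 (E)-3-[3-(benzyloxy)-4-hydroxyphenyl]prop-2-enoic acid
Conditions: pyridine, piperidine (cat.), 85 °C; then aq. HCl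
Reagents that add atoms: none
Why: Knoevenagel–Doebner condensation with decarboxylation gives the E-cinnamic acid and tolerates the free phenol, as in the vanillin to ferulic acid reaction.

Step 2
Reactants: 3 (E)-3-[3-(benzyloxy)-4-hydroxyphenyl]prop-2-enoic acid; 4 (2S,5S)-2,5-dimethylpyrrolidine
Product: 5 (E)-3-[3-(benzyloxy)-4-hydroxyphenyl]-1-[(2S,5S)-2,5-dimethylpyrrolidin-1-yl]prop-2-en-1-one
Conditions: EDC·HCl, HOBt (cat.), CH2Cl2/DMF, 0 °C → 40 °C
Reagents that add atoms: none
Why: Carbodiimide amide coupling through the HOBt active ester acylates the secondary amine and leaves the E-alkene and both pyrrolidine stereocentres untouched.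

Step 3
Reactants: 6 methyl (E)-3-(4-hydroxy-3,5-dimethoxyphenyl)prop-2-enoate (methyl sinapate)
Product: 7 (E)-4-(3-hydroxyprop-1-enyl)-2,6-dimethoxyphenol (sinapyl alcohol)
Conditions: (i-Bu)2AlH (4 equiv), toluene, 0 °C; aq. potassium sodium tartrate
Reagents that add atoms: none
Why: (i-Bu)2AlH 1,2-reduction of the cinnamate ester gives the allylic alcohol without conjugate reduction, the standard monolignol preparation.

Step 4
Reactants: 5 (E)-3-[3-(benzyloxy)-4-hydroxyphenyl]-1-[(2S,5S)-2,5-dimethylpyrrolidin-1-yl]prop-2-en-1-one; 7 sinapyl alcohol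
Product: 10 (3S,3aR,6S,6aS)-6-[3-(benzyloxy)-4-hydroxyphenyl]-3-(4-hydroxy-3,5-dimethoxyphenyl)tetrahydro-1H,3H-furo[3,4-c]furan-1-one, via bis-quinone methide 8 (not isolated), via cyclic iminium ether 9 (not isolated)
Conditions: Ag2O (2.2 equiv), 5 (2 equiv), 7 added over 2 h, CH2Cl2/acetone 2:1, 0 °C → rt, dark; filter; THF/H2O, AcOH (pH 4), rt
Reagents that add atoms: water (O)
Why: Proposed new method: Ag2O oxidises both phenols by one electron and the two phenoxy radicals cross-couple C8–C8′ to bis-quinone methide 8; the CH2OH then adds 5-exo to the caffeoyl quinone methide (tetrahydrofuran ring) and the amide carbonyl oxygen adds 5-exo to the syringyl quinone methide (lactone ring as iminium ether 9), each with the neighbouring C–H eclipsing the quinone methide plane (A(1,3) strain) so that both aryl groups end up exo, and water at pH 4 hydrolyses 9 to the lactone and releases the amine. In the s-cis amide the pyrrolidine methyl next to C8 shields one face of the α-amide radical, so C6a forms S, and only the C8′ epimer that can bicyclise (C3a R) gives 10. Closest known reaction types are Ag2O or FeCl3 8–8′ dehydrodimerisation of hydroxycinnamates and monolignols to furofurans, trans-2,5-dimethylpyrrolidine amide control of α-amide radicals, and iodolactonisation of tertiary amides with loss of the amine.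

Step 5
Reactants: 10 (3S,3aR,6S,6aS)-6-[3-(benzyloxy)-4-hydroxyphenyl]-3-(4-hydroxy-3,5-dimethoxyphenyl)tetrahydro-1H,3H-furo[3,4-c]furan-1-one
Product: 11 (3S,3aR,6S,6aS)-3-[4-(benzyloxy)-3,5-dimethoxyphenyl]-6-[3,4-bis(benzyloxy)phenyl]tetrahydro-1H,3H-furo[3,4-c]furan-1-one
Conditions: BnBr (2.5 equiv), K2CO3, DMF, rt
Reagents that add atoms: benzyl bromide (BrCc1ccccc1)
Why: Williamson etherification caps both phenols, which allows the enolate chemistry and shuts off phenoxide-triggered ring opening; K2CO3 is too weak to enolise the lactone, so no stereocentre is touched.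

Step 6
Reactants: 11 (3S,3aR,6S,6aS)-3-[4-(benzyloxy)-3,5-dimethoxyphenyl]-6-[3,4-bis(benzyloxy)phenyl]tetrahydro-1H,3H-furo[3,4-c]furan-1-one
Product: 12 (3S,3aR,6R,6aR)-3-[4-(benzyloxy)-3,5-dimethoxyphenyl]-6-[3,4-bis(benzyloxy)phenyl]-6a-(phenylselanyl)tetrahydro-1H,3H-furo[3,4-c]furan-1-one
Conditions: LiN(i-Pr)2, THF, −78 °C; PhSeBr, −78 °C
Reagents that add atoms: phenylselenyl bromide (Br[Se]c1ccccc1)
Why: The kinetic lithium enolate of the lactone is selenenylated (enolate α-selenenylation) on the convex face, the only face that keeps the cis ring fusion, so SePh is cis to H3a and trans to H6; the descriptor changes at C6 and C6a are CIP effects only.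

Step 7
Reactants: 12 (3S,3aR,6R,6aR)-3-[4-(benzyloxy)-3,5-dimethoxyphenyl]-6-[3,4-bis(benzyloxy)phenyl]-6a-(phenylselanyl)tetrahydro-1H,3H-furo[3,4-c]furan-1-one
Product: 14 (3R,6R)-3-[4-(benzyloxy)-3,5-dimethoxyphenyl]-6-[3,4-bis(benzyloxy)phenyl]-4,6-dihydro-1H,3H-furo[3,4-c]furan-1-one, via selenoxide 13 (not isolated)
Conditions: 30% H2O2, pyridine, CH2Cl2, 0 °C → rt
Reagents that add atoms: none
Why: Selenoxide syn-elimination can only use H3a, because H6 is anti to selenium and elimination toward an ether carbon is disfavoured; the C3a=C6a butenolide therefore forms, which erases both bridgehead centres while C3 and C6 keep the two aryl groups cis on one face (R,R here is a CIP change only).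

Step 8
Reactants: 14 (3R,6R)-3-[4-(benzyloxy)-3,5-dimethoxyphenyl]-6-[3,4-bis(benzyloxy)phenyl]-4,6-dihydro-1H,3H-furo[3,4-c]furan-1-one
Product: 15 (3S,3aS,6S,6aR)-6-(3,4-dihydroxyphenyl)-3-(4-hydroxy-3,5-dimethoxyphenyl)tetrahydro-1H,3H-furo[3,4-c]furan-1-one
Conditions: H2 (3 atm), 10% Pd/C, EtOAc, rt; stop at full conversion
Reagents that add atoms: none
Why: Heterogeneous syn-hydrogenation adds H2 to the strained tetrasubstituted alkene from the face opposite both aryl groups, setting C3a (S) and C6a (R) with all four ring hydrogens cis, and the three aryl benzyl ethers are hydrogenolysed in the same pot under neutral conditions that do not epimerise the endo aryl groups.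

## Compound list

1 | 3-(benzyloxy)-4-hydroxybenzaldehyde | O=Cc1ccc(O)c(OCc2ccccc2)c1 | starting material
2 | malonic acid | OC(=O)CC(=O)O | starting material
3 | (E)-3-[3-(benzyloxy)-4-hydroxyphenyl]prop-2-enoic acid | OC(=O)/C=C/c1ccc(O)c(OCc2ccccc2)c1 | intermediate
4 | (2S,5S)-2,5-dimethylpyrrolidine | C[C@H]1CC[C@H](C)N1 | starting material
5 | (E)-3-[3-(benzyloxy)-4-hydroxyphenyl]-1-[(2S,5S)-2,5-dimethylpyrrolidin-1-yl]prop-2-en-1-one | C[C@H]1CC[C@H](C)N1C(=O)/C=C/c1ccc(O)c(OCc2ccccc2)c1 | intermediate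
6 | methyl (E)-3-(4-hydroxy-3,5-dimethoxyphenyl)prop-2-enoate | COC(=O)/C=C/c1cc(OC)c(O)c(OC)c1 | starting material
7 | (E)-4-(3-hydroxyprop-1-enyl)-2,6-dimethoxyphenol | OC/C=C/c1cc(OC)c(O)c(OC)c1 | intermediate
8 | (2R,3R)-2-[(3-benzyloxy-4-oxocyclohexa-2,5-dien-1-ylidene)methyl]-3-[(3,5-dimethoxy-4-oxocyclohexa-2,5-dien-1-ylidene)methyl]-1-[(2S,5S)-2,5-dimethylpyrrolidin-1-yl]-4-hydroxybutan-1-one (bis-quinone methide) | O=C1C=CC(=C[C@H]([C@H](CO)C=C2C=C(OC)C(=O)C(OC)=C2)C(=O)N2[C@@H](C)CC[C@@H]2C)C=C1OCc1ccccc1 | intermediate (not isolated)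
9 | cyclic iminium ether: the bicycle of 10 with C1 bearing the (2S,5S)-2,5-dimethylpyrrolidin-1-ium-1-ylidene group in place of =O; zwitterion with the syringyl phenolate | Oc1ccc(cc1OCc1ccccc1)[C@@H]1[C@H]2C(=[N+]3[C@@H](C)CC[C@@H]3C)O[C@@H]([C@H]2CO1)c1cc(OC)c([O-])c(OC)c1 | intermediate (not isolated)
10 | (3S,3aR,6S,6aS)-6-[3-(benzyloxy)-4-hydroxyphenyl]-3-(4-hydroxy-3,5-dimethoxyphenyl)tetrahydro-1H,3H-furo[3,4-c]furan-1-one (both aryls exo) | Oc1ccc(cc1OCc1ccccc1)[C@@H]1[C@H]2C(=O)O[C@@H]([C@H]2CO1)c1cc(OC)c(O)c(OC)c1 | intermediate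
11 | (3S,3aR,6S,6aS)-3-[4-(benzyloxy)-3,5-dimethoxyphenyl]-6-[3,4-bis(benzyloxy)phenyl]tetrahydro-1H,3H-furo[3,4-c]furan-1-one | O(Cc1ccccc1)c1ccc(cc1OCc1ccccc1)[C@@H]1[C@H]2C(=O)O[C@@H]([C@H]2CO1)c1cc(OC)c(OCc2ccccc2)c(OC)c1 | intermediate
12 | (3S,3aR,6R,6aR)-3-[4-(benzyloxy)-3,5-dimethoxyphenyl]-6-[3,4-bis(benzyloxy)phenyl]-6a-(phenylselanyl)tetrahydro-1H,3H-furo[3,4-c]furan-1-one | O(Cc1ccccc1)c1ccc(cc1OCc1ccccc1)[C@@H]1[C@@]2([Se]c3ccccc3)C(=O)O[C@@H]([C@H]2CO1)c1cc(OC)c(OCc2ccccc2)c(OC)c1 | intermediate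
13 | selenoxide of 12 (mixture at selenium) | O(Cc1ccccc1)c1ccc(cc1OCc1ccccc1)[C@@H]1[C@@]2([Se](=O)c3ccccc3)C(=O)O[C@@H]([C@H]2CO1)c1cc(OC)c(OCc2ccccc2)c(OC)c1 | intermediate (not isolated)
14 | (3R,6R)-3-[4-(benzyloxy)-3,5-dimethoxyphenyl]-6-[3,4-bis(benzyloxy)phenyl]-4,6-dihydro-1H,3H-furo[3,4-c]furan-1-one (aryls cis) | O(Cc1ccccc1)c1ccc(cc1OCc1ccccc1)[C@H]1OCC2=C1C(=O)O[C@@H]2c1cc(OC)c(OCc2ccccc2)c(OC)c1 | intermediate
15 | (3S,3aS,6S,6aR)-6-(3,4-dihydroxyphenyl)-3-(4-hydroxy-3,5-dimethoxyphenyl)tetrahydro-1H,3H-furo[3,4-c]furan-1-one | COc1cc([C@H]2OC(=O)[C@@H]3[C@H]2CO[C@@H]3c2ccc(O)c(O)c2)cc(OC)c1O | target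

## Step count and risks

Total steps: 8. Longest linear sequence: 7 (steps 1, 2, 4, 5, 6, 7, 8).

**Step 4** is the most likely to fail. Homo-coupling, 8–O–4 and 8–5 cross-coupling and the non-cyclising C8′ epimer all compete, so a yield of roughly 10–25% is expected. The facial selectivity of a radical–radical coupling is unproven; the sense of induction must be confirmed on 10, and the enantiomeric purity would be raised by crystallising 11. Fallback: set out from acid 3 and alcohol 7 without the auxiliary and couple them with FeCl3·6H2O in acetone/water, where the free carboxylic acid itself traps the syringyl quinone methide. This gives the racemic exo,exo lactone, that is 10 together with its mirror image (3R,3aS,6R,6aR)-lactone F1. The two are separated by preparative chiral SFC and 10 comes back to the route at step 5.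

**Step 7** may fail because the selenoxide has to form a strained ring-fusion alkene, and the butenolide has an acidic benzylic γ-hydrogen. Fallback: set out from 11, hydroxylate the lithium enolate (LiN(SiMe3)2, then 2-(phenylsulfonyl)-3-phenyloxaziridine) on the convex face to the 6a-hydroxy lactone F2, and dehydrate it with the Burgess reagent in warm benzene. This is a syn-elimination through a sulfamate ester in which again only H3a is available, and it returns to the route at 14.

**Step 8** may fail through Pd-mediated hydrogenolysis of the allylic and benzylic lactone C–O bond, or through migration of the double bond to the unreactive enol-ether position before reduction. Fallback: set out from 14 and carry out a conjugate reduction with stoichiometric [(Ph3P)CuH]6 in moist toluene. Hydride adds to C3a anti to the aryl groups and the enolate is protonated on the convex face, giving the all-cis tribenzyl lactone F3. A brief transfer hydrogenolysis (Pd/C, 1,4-cyclohexadiene, EtOAc) then removes the benzyl groups and arrives at 15.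

## Further compounds

F1 | step 4 | (3R,3aS,6R,6aR)-6-[3-(benzyloxy)-4-hydroxyphenyl]-3-(4-hydroxy-3,5-dimethoxyphenyl)tetrahydro-1H,3H-furo[3,4-c]furan-1-one | Oc1ccc(cc1OCc1ccccc1)[C@H]1[C@@H]2C(=O)O[C@H]([C@@H]2CO1)c1cc(OC)c(O)c(OC)c1
F2 | step 7 | (3S,3aR,6R,6aR)-3-[4-(benzyloxy)-3,5-dimethoxyphenyl]-6-[3,4-bis(benzyloxy)phenyl]-6a-hydroxytetrahydro-1H,3H-furo[3,4-c]furan-1-one | O(Cc1ccccc1)c1ccc(cc1OCc1ccccc1)[C@@H]1[C@@]2(O)C(=O)O[C@@H]([C@H]2CO1)c1cc(OC)c(OCc2ccccc2)c(OC)c1
F3 | step 8 | (3S,3aS,6S,6aR)-3-[4-(benzyloxy)-3,5-dimethoxyphenyl]-6-[3,4-bis(benzyloxy)phenyl]tetrahydro-1H,3H-furo[3,4-c]furan-1-one | O(Cc1ccccc1)c1ccc(cc1OCc1ccccc1)[C@@H]1[C@@H]2C(=O)O[C@@H]([C@@H]2CO1)c1cc(OC)c(OCc2ccccc2)c(OC)c1
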